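**Plan**

1. Retrosynthesis opens the cyclohexene whose six carbons are the quaternary C(CO2Me), its CH–C(=O) neighbour, a CH2, the tetrasubstituted C(Me)=C olefin and the allylic CH. A retro-[4+2] across the two sp3–sp3 bonds that flank the C(Me)=C unit gives a 14-membered triketone with an (E)-MeO2C–C=CH–C(=O) dienophile and a tetrahydropyran-bridged 14-membered 1,3-diene carrying an isopropenyl group.
2. Dienophile half: cut the dienone C–C(OH) bond (Nozaki–Hiyama–Kishi ring closure), the enone carbinol C–C bond (alkenylzinc addition) and the CH(iPr)–C(NO2) bond (organocatalytic nitro-Michael). The enoate comes from a Morita–Baylis–Hillman acetate.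
3. Diene half: cut the diene C–C bond (Heck ring closure onto an α-methylene lactone), the lactone (Hosomi–Sakurai/lactonization) and the tetrahydropyran C–O bond (6-exo epoxide opening). The chain comes from geranyl bromide.
4. Forward order: each half goes from open chain to 14-membered ring (steps 1–12 and 13–28); the cyclohexene is formed last by joining the halves.
5. Stereochemistry: the (S)-prolinol catalyst sets the isopropyl carbon. Shi epoxide plus inversion by ArCH2OH, and Sharpless epoxide plus inversion on ring closure, set the four C–O centres of the tetrahydropyran region. Felkin–Anh addition sets the acetoxy carbon.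
6. The three centres of the cyclohexene come from the (E)-dienophile geometry, an ester-endo approach and the facial bias of both macrocycles.

Key step: step 29

Remark: carbinol carbons that are later oxidized to ketones (in 3, 7, 17, 20) are carried as epimer mixtures. The L-fructose-derived Shi ketone is assumed to give the (S,S)-epoxide by the usual spiro model, and both macrocycles are assumed to react on their outer faces in step 29.

**Dienophile half (steps 1–12)**

Step 1
Reactants: 1 methyl acrylate; 2 2,2-dimethoxyacetaldehyde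
Product: 3 methyl 3-hydroxy-4,4-dimethoxy-2-methylidenebutanoate (racemic)
Conditions: DABCO (0.5 equiv), 1,4-dioxane/H2O, rt
Reagents that add atoms: none
Why: Morita–Baylis–Hillman reaction of the acrylate–amine zwitterion with a reactive α,α-dialkoxy aldehyde; the carbinol carbon becomes sp2 in step 3, so the racemate serves.

Step 2
Reactants: 3 methyl 3-hydroxy-4,4-dimethoxy-2-methylidenebutanoate
Product: 4 methyl 3-acetoxy-4,4-dimethoxy-2-methylidenebutanoate
Conditions: Ac2O, pyridine, DMAP (cat.), CH2Cl2, 0 °C
Reagents that add atoms: acetic anhydride, CC(=O)OC(C)=O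
Why: Acylation of the secondary alcohol installs the leaving group for the allylic substitution.

Step 3
Reactants: 4 methyl 3-acetoxy-4,4-dimethoxy-2-methylidenebutanoate
Product: 5 methyl (E)-4,4-dimethoxy-2-(2-nitroethyl)but-2-enoate
Conditions: MeNO2 (10 equiv), K2CO3, THF/H2O, rt
Reagents that add atoms: nitromethane, C[N+](=O)[O-]
Why: SN2' substitution (conjugate addition of the nitronate to the methylidene carbon, then E1cB loss of acetate) should give the trisubstituted enoate with the acetal carbon trans to the ester, the usual outcome for ester-derived Baylis–Hillman acetates.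

Step 4
Reactants: 5 methyl (E)-4,4-dimethoxy-2-(2-nitroethyl)but-2-enoate; 6 (E)-4-methylpent-2-enal
Product: 7 methyl (E)-4,4-dimethoxy-2-[(3S)-2-nitro-5-oxo-3-(propan-2-yl)pentyl]but-2-enoate (both epimers at the nitro carbon)
Conditions: (S)-α,α-diphenylprolinol trimethylsilyl ether (10 mol %), PhCO2H (20 mol %), MeOH, rt
Reagents that add atoms: none
Why: Iminium-catalysed asymmetric Michael addition of a nitroalkane to an enal; the nitronate adds to the β-carbon on the face away from the diphenyl(silyloxy)methyl group, which sets the isopropyl-bearing centre as (S), and the nitro carbon is a masked ketone.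

Step 5
Reactants: 7 methyl (E)-4,4-dimethoxy-2-[(3S)-2-nitro-5-oxo-3-(propan-2-yl)pentyl]but-2-enoate
Product: 9 methyl (E)-4,4-dimethoxy-2-[(3S)-2,5-dioxo-3-(propan-2-yl)pentyl]but-2-enoate, via sodium nitronate 8 (not isolated)
Conditions: NaOMe, MeOH, 0 °C; then aq. TiCl3, NH4OAc (pH 5–6), THF, rt
Reagents that add atoms: water, O
Why: Nef reaction (reduction of the nitronate by trivalent titanium to the imine, hydrolysis in the buffer) should unmask the ketone at a pH that spares the aldehyde, the dimethyl acetal and the new α-stereocentre.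

Step 6
Reactants: 10 pent-3-yn-1-ol
Product: 11 5-bromopent-2-yne
Conditions: CBr4, PPh3, CH2Cl2, 0 °C
Reagents that add atoms: carbon tetrabromide, BrC(Br)(Br)Br
Why: Appel bromination of a primary alcohol.

Step 7
Reactants: 11 5-bromopent-2-yne
Product: 14 (Z)-1-iodo-2-methylhept-1-en-5-yne, via pent-3-ynylmagnesium bromide 12 (not isolated), via (Z)-alkenylcopper 13 (not isolated)
Conditions: Mg, Et2O; CuBr·SMe2, Et2O/SMe2, −45 °C; propyne, −25 °C; I2, −50 → 0 °C
Reagents that add atoms: propyne, CC#C; iodine, II
Why: Carbocupration of propyne (syn addition, alkyl group to the internal carbon) followed by iodinolysis with retention should give the iodoalkene with iodine cis to the CH2CH2 chain, the geometry of the later (Z)-enone.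

Step 8
Reactants: 14 (Z)-1-iodo-2-methylhept-1-en-5-yne; 9 methyl (E)-4,4-dimethoxy-2-[(3S)-2,5-dioxo-3-(propan-2-yl)pentyl]but-2-enoate
Product: 17 methyl (E)-2-[(3S,6E,10Z)-5-hydroxy-11-iodo-6,10-dimethyl-2-oxo-3-(propan-2-yl)undeca-6,10-dien-1-yl]-4,4-dimethoxybut-2-enoate (both carbinol epimers), via alkenylzirconocene 15 (not isolated), via alkenyl(methyl)zinc 16 (not isolated)
Conditions: Cp2Zr(H)Cl, CH2Cl2, rt; Me2Zn, toluene, −65 °C; then 9, 0 °C; aq. NH4Cl
Reagents that add atoms: none
Why: Syn hydrozirconation places zirconium on the less hindered, methyl-bearing alkyne carbon; zirconium-to-zinc transmetalation and 1,2-addition to the aldehyde (faster than to ketone or ester) should give the (E)-trisubstituted allylic alcohol, whose carbinol carbon is oxidized next.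

Step 9
Reactants: 17 allylic alcohol (name as in step 8)
Product: 18 methyl (E)-2-[(3S,6E,10Z)-11-iodo-6,10-dimethyl-2,5-dioxo-3-(propan-2-yl)undeca-6,10-dien-1-yl]-4,4-dimethoxybut-2-enoate
Conditions: DMP, NaHCO3, CH2Cl2, 0 °C
Reagents that add atoms: none
Why: Dess–Martin oxidation of the allylic alcohol to the (E)-enone under buffered, non-epimerizing conditions removes the acid-labile allylic carbinol before the acetal is opened.

Step 10
Reactants: 18 enone acetal (name as in step 9)
Product: 19 methyl (E)-2-[(3S,6E,10Z)-11-iodo-6,10-dimethyl-2,5-dioxo-3-(propan-2-yl)undeca-6,10-dien-1-yl]-4-oxobut-2-enoate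
Conditions: Amberlyst-15, acetone/H2O, rt
Reagents that add atoms: water, O
Why: Acid-catalysed hydrolysis of the dimethyl acetal; the (E) geometry keeps aldehyde and ester on opposite sides, so no butenolide can form.

Step 11
Reactants: 19 enal (name as in step 10)
Product: 20 methyl (1E,4Z,8E,12S)-3-hydroxy-5,9-dimethyl-10,13-dioxo-12-(propan-2-yl)cyclotetradeca-1,4,8-triene-1-carboxylate (both carbinol epimers)
Conditions: CrCl2 (10 equiv), NiCl2 (cat.), DMSO/THF, rt, 2 mM (slow addition)
Reagents that add atoms: none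
Why: Intramolecular Nozaki–Hiyama–Kishi reaction (oxidative addition of the alkenyl iodide to zerovalent nickel, transfer to chromium, addition to the aldehyde only) should close the 14-membered ring with retention of the (Z) olefin while ketones and ester are tolerated.

Step 12
Reactants: 20 macrocyclic bis-allylic alcohol (name as in step 11)
Product: 21 methyl (1E,4Z,8E,12S)-5,9-dimethyl-3,10,13-trioxo-12-(propan-2-yl)cyclotetradeca-1,4,8-triene-1-carboxylate (dienophile half)
Conditions: DMP, NaHCO3, CH2Cl2, 0 °C
Reagents that add atoms: none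
Why: Dess–Martin oxidation of the bis-allylic alcohol gives the cross-conjugated dienone without base, so the olefin positions, the (Z) geometry and the α-stereocentre are kept.

**Diene half (steps 13–28)**

Step 13
Reactants: 22 geranyl bromide [(2E)-1-bromo-3,7-dimethylocta-2,6-diene]
Product: 24 (5E)-6,10-dimethylundeca-5,9-dien-1-yne, via TMS-enyne 23 (not isolated)
Conditions: 1-(trimethylsilyl)propyne, n-BuLi, THF, −78 °C; then 22, −78 → 0 °C; then TBAF, THF, rt
Reagents that add atoms: 1-(trimethylsilyl)propyne, CC#C[Si](C)(C)C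
Why: SN2 alkylation of the silyl-stabilized propargyllithium at the primary allylic bromide, then fluoride cleavage of the C–Si bond.

Step 14
Reactants: 24 (5E)-6,10-dimethylundeca-5,9-dien-1-yne
Product: 26 (1E,5E)-1-iodo-2,6,10-trimethylundeca-1,5,9-triene, via alkenylalane 25 (not isolated)
Conditions: Me3Al, Cp2ZrCl2 (cat.), CH2Cl2, 0 °C → rt; then I2, THF, −30 °C
Reagents that add atoms: trimethylaluminium, C[Al](C)C; iodine, II
Why: Negishi carboalumination (syn, methyl to the internal alkyne carbon) and iodinolysis with retention should give the (E)-iodoalkene needed for the later Heck closure.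

Step 15
Reactants: 26 (1E,5E)-1-iodo-2,6,10-trimethylundeca-1,5,9-triene
Product: 27 (2E,6E,10E)-11-iodo-2,6,10-trimethylundeca-2,6,10-trien-1-ol
Conditions: SeO2 (cat.), t-BuOOH, salicylic acid (cat.), CH2Cl2, rt
Reagents that add atoms: tert-butyl hydroperoxide, CC(C)(C)OO
Why: SeO2-catalysed allylic oxidation (ene reaction, then [2,3] shift) is selective for the (E)-methyl of the terminal trisubstituted olefin; the iodoalkene is deactivated.

Step 16
Reactants: 27 (2E,6E,10E)-11-iodo-2,6,10-trimethylundeca-2,6,10-trien-1-ol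
Product: 28 (2E,6E,10E)-11-iodo-2,6,10-trimethylundeca-2,6,10-trien-1-yl acetate
Conditions: Ac2O, pyridine, DMAP (cat.), CH2Cl2, 0 °C
Reagents that add atoms: acetic anhydride, CC(=O)OC(C)=O
Why: Acetylation makes the neighbouring olefin electron-poor, so that only the central olefin is epoxidized in step 17.

Step 17
Reactants: 28 (2E,6E,10E)-11-iodo-2,6,10-trimethylundeca-2,6,10-trien-1-yl acetate
Product: 29 (2E)-5-{(2S,3S)-3-[(3E)-4-iodo-3-methylbut-3-en-1-yl]-2-methyloxiran-2-yl}-2-methylpent-2-en-1-yl acetate
Conditions: ent-Shi ketone (L-fructose-derived, 30 mol %), Oxone, K2CO3, Bu4NHSO4, MeCN/(MeO)2CH2–aq. buffer (pH 10.5), 0 °C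
Reagents that add atoms: potassium peroxymonosulfate (KHSO5 of Oxone), [K+].[O-]S(=O)(=O)OO
Why: Shi epoxidation by the chiral dioxirane attacks the only electron-rich trisubstituted olefin (the others carry an allylic acetate or iodine), and the spiro transition state of the L-fructose-derived ketone should give the (S,S)-epoxide.

Step 18
Reactants: 29 epoxide (name as in step 17)
Product: 30 (2E,6R,7S,10E)-7-hydroxy-11-iodo-6-[(4-methoxybenzyl)oxy]-2,6,10-trimethylundeca-2,10-dien-1-yl acetate
Conditions: 4-MeOC6H4CH2OH (5 equiv), BF3·OEt2 (cat.), CH2Cl2, −40 °C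
Reagents that add atoms: 4-methoxybenzyl alcohol, COc1ccc(CO)cc1
Why: Lewis-acid-catalysed epoxide alcoholysis at the tertiary carbon with inversion sets the tertiary C–O centre and leaves only the secondary hydroxyl free for the later ring closure.

Step 19
Reactants: 30 acetate (name as in step 18)
Product: 31 (2E,6R,7S,10E)-11-iodo-6-[(4-methoxybenzyl)oxy]-2,6,10-trimethylundeca-2,10-diene-1,7-diol
Conditions: K2CO3 (cat.), MeOH, 0 °C → rt
Reagents that add atoms: none
Why: Base-catalysed transesterification frees the allylic alcohol that directs the next epoxidation.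

Step 20
Reactants: 31 diol (name as in step 19)
Product: 33 (2S)-2-{(2R,5R,6S)-6-[(3E)-4-iodo-3-methylbut-3-en-1-yl]-5-[(4-methoxybenzyl)oxy]-5-methyloxan-2-yl}propane-1,2-diol (2,6-trans-tetrahydropyran), via epoxy alcohol 32 (not isolated)
Conditions: Ti(OiPr)4, L-(+)-diethyl tartrate, t-BuOOH, 4 Å MS, CH2Cl2, −20 °C; then CSA (cat.), CH2Cl2, 0 °C
Reagents that add atoms: tert-butyl hydroperoxide, CC(C)(C)OO
Why: Sharpless asymmetric epoxidation with L-(+)-tartrate gives the (2S,3S)-epoxy alcohol, and acid-catalysed 6-exo opening at the secondary epoxide carbon by the secondary hydroxyl (inversion) closes the 2,6-trans-tetrahydropyran; the tertiary oxygen is blocked as its ether, so the faster 5-exo closure is excluded.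

Step 21
Reactants: 33 tetrahydropyran diol (name as in step 20)
Product: 34 bis(triethylsilyl) ether of 33 (primary and tertiary oxygen silylated)
Conditions: Et3SiOTf, 2,6-lutidine, CH2Cl2, −78 → 0 °C
Reagents that add atoms: triethylsilyl triflate, CC[Si](CC)(CC)OS(=O)(=O)C(F)(F)F
Why: Silyl triflate silylates both the primary and the tertiary hydroxyl; the tertiary silyl ether is the non-chelating group needed in step 23.

Step 22
Reactants: 34 bis(triethylsilyl) ether
Product: 35 (2R)-2-{(2R,5R,6S)-6-[(3E)-4-iodo-3-methylbut-3-en-1-yl]-5-[(4-methoxybenzyl)oxy]-5-methyloxan-2-yl}-2-[(triethylsilyl)oxy]propanal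
Conditions: (COCl)2, DMSO, CH2Cl2, −78 → −30 °C; Et3N
Reagents that add atoms: none
Why: Swern conditions cleave and oxidize the primary triethylsilyl ether selectively and leave the tertiary one; the aldehyde has no α-hydrogen and cannot epimerize.

Step 23
Reactants: 35 α-silyloxy aldehyde (name as in step 22)
Product: 37 (5S)-5-[(1R)-1-hydroxy-1-{(2R,5R,6S)-6-[(3E)-4-iodo-3-methylbut-3-en-1-yl]-5-[(4-methoxybenzyl)oxy]-5-methyloxan-2-yl}ethyl]-3-methylideneoxolan-2-one, via hydroxy ester 36 (not isolated)
Conditions: ethyl 2-(trimethylsilylmethyl)acrylate, BF3·OEt2, CH2Cl2, −78 °C; then TsOH·H2O, MeOH/CH2Cl2, rt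
Reagents that add atoms: ethyl 2-(trimethylsilylmethyl)acrylate, CCOC(=O)C(=C)C[Si](C)(C)C
Why: Hosomi–Sakurai addition through an open transition state under polar Felkin–Anh control (nucleophile anti to the C–OSi bond and past the methyl group) should set the secondary carbinol centre; acid then closes the α-methylene-γ-butyrolactone and removes the tertiary silyl ether.

Step 24
Reactants: 37 lactone 4-methoxybenzyl ether (name as in step 23)
Product: 38 (5S)-5-[(1R)-1-hydroxy-1-{(2R,5R,6S)-5-hydroxy-6-[(3E)-4-iodo-3-methylbut-3-en-1-yl]-5-methyloxan-2-yl}ethyl]-3-methylideneoxolan-2-one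
Conditions: DDQ, CH2Cl2/pH 7 buffer, 0 °C
Reagents that add atoms: none
Why: Oxidative cleavage of the 4-methoxybenzyl ether (hydride abstraction, hydrolysis of the oxocarbenium ion) frees the tertiary alcohol before the electron-rich triene exists.

Step 25
Reactants: 38 iodoalkenyl α-methylene lactone (name as in step 24)
Product: 39 tricyclic dienyl lactone: 14-membered carbocycle bridged by the 2,6-trans-tetrahydropyran and fused to an (E)-α-alkylidene-γ-butyrolactone, (1E,3E)-diene, two tertiary alcohols
Conditions: Pd(OAc)2 (20 mol %), Bu4NCl, K2CO3, DMF, 60 °C, 2 mM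
Reagents that add atoms: none
Why: Intramolecular Heck reaction (oxidative addition of the alkenyl iodide, syn insertion at the unsubstituted carbon of the exocyclic methylene, syn β-hydride elimination from the new CH2) should close the 14-membered ring as the (E)-alkylidene lactone, the known outcome for α-methylene-γ-butyrolactones.

Step 26
Reactants: 39 tricyclic dienyl lactone
Product: 40 hydroxy methyl ketone: the 14-membered diene ring with acetyl on the ring olefin carbon and a free secondary alcohol (in equilibrium with its cyclic hemiketal)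
Conditions: MeLi (3.3 equiv), THF, −78 °C; aq. NH4Cl at −78 °C
Reagents that add atoms: methyllithium, [Li]C
Why: 1,2-Addition of methyllithium to the lactone carbonyl stops after one methyl because the tetrahedral lithium alkoxide persists at −78 °C; two equivalents are used up by the tertiary hydroxyls.

Step 27
Reactants: 40 hydroxy methyl ketone
Product: 41 triene triol: the 14-membered (1E,3E)-diene ring with isopropenyl on C1, free secondary alcohol at C13, tertiary alcohols at C8 and C12, ether bridge C7–O–C11 (cembrane numbering)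
Conditions: Ph3PCH3Br, KOtBu, THF, 0 °C → rt
Reagents that add atoms: methyltriphenylphosphonium bromide, C[P+](c1ccccc1)(c1ccccc1)c1ccccc1.[Br-]
Why: Wittig methylenation of the ketone (through the open hydroxy ketone form) turns the acetyl into the isopropenyl group and completes the s-cis-capable diene.

Step 28
Reactants: 41 triene triol
Product: 42 diene half: 13-acetate of 41
Conditions: Ac2O, pyridine, DMAP (cat.), CH2Cl2, 0 °C
Reagents that add atoms: acetic anhydride, CC(=O)OC(C)=O
Why: Acylation is selective for the secondary alcohol over the two hindered tertiary alcohols.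

**Union**

Step 29
Reactants: 21 dienophile half (methyl (1E,4Z,8E,12S)-5,9-dimethyl-3,10,13-trioxo-12-(propan-2-yl)cyclotetradeca-1,4,8-triene-1-carboxylate); 42 diene half
Product: 43 bisglaucumlide C
Conditions: 21 (1 equiv), 42 (1.3 equiv), BHT (cat.), toluene (1 M), 90 °C, sealed tube, argon, dark
Reagents that add atoms: none
Why: A concerted but asynchronous intermolecular Diels–Alder reaction joins the isopropenyl/ring-olefin diene of 42 to the MeO2C–C=CH–C(=O) olefin of 21, and its closest known type is the thermal [4+2] of 2,3-disubstituted 1,3-dienes with 4-oxo-2-enoates in biomimetic unions of two cembranoid halves. The cyclohexene is closed by this [4+2] mode, with the bond from the diene CH2 terminus to the CH next to the ketone formed ahead of the bond from the substituted diene terminus to the C(CO2Me) carbon. The trans relation of ester and acyl on the quaternary carbon and its CH neighbour follows from the (E) dienophile, since addition is suprafacial. The allylic CH centre should follow from the transition state with the ester endo and the whole 14-membered dienophile ring exo, which places the outside dienyl substituent cis to the ester. The absolute sense rests on peripheral attack on both macrocycles, biased on 21 by the isopropyl-bearing centre and on 42 by the acetoxy-bearing, tetrahydropyran-bridged segment next to the diene. Chemoselectivity should come from the double activation of the one olefin in 21 and from the fact that only the isopropenyl diene of 42 can reach an unhindered s-cis form; regioselectivity should come from the unhindered CH2 terminus bonding first to the less hindered dienophile carbon, with developing charge stabilized by the ester and the pentadienyl system.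

**Compound list**

1 | methyl acrylate | C=CC(=O)OC | starting material
2 | 2,2-dimethoxyacetaldehyde | COC(OC)C=O | starting material
3 | methyl 3-hydroxy-4,4-dimethoxy-2-methylidenebutanoate (racemic) | COC(OC)C(O)C(=C)C(=O)OC | intermediate
4 | methyl 3-acetoxy-4,4-dimethoxy-2-methylidenebutanoate | COC(OC)C(OC(C)=O)C(=C)C(=O)OC | intermediate
5 | methyl (E)-4,4-dimethoxy-2-(2-nitroethyl)but-2-enoate | COC(=O)/C(CC[N+](=O)[O-])=C/C(OC)OC | intermediate
6 | (E)-4-methylpent-2-enal | CC(C)/C=C/C=O | starting material
7 | methyl (E)-4,4-dimethoxy-2-[(3S)-2-nitro-5-oxo-3-(propan-2-yl)pentyl]but-2-enoate | COC(=O)/C(CC([N+](=O)[O-])[C@@H](CC=O)C(C)C)=C/C(OC)OC | intermediate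
8 | sodium nitronate of 7 | COC(=O)/C(CC(=[N+]([O-])[O-])[C@@H](CC=O)C(C)C)=C/C(OC)OC.[Na+] | intermediate (not isolated)
9 | methyl (E)-4,4-dimethoxy-2-[(3S)-2,5-dioxo-3-(propan-2-yl)pentyl]but-2-enoate | COC(=O)/C(CC(=O)[C@@H](CC=O)C(C)C)=C/C(OC)OC | intermediate
10 | pent-3-yn-1-ol | CC#CCCO | starting material
11 | 5-bromopent-2-yne | CC#CCCBr | intermediate
12 | pent-3-ynylmagnesium bromide | CC#CCC[Mg]Br | intermediate (not isolated)
13 | (Z)-(2-methylhept-1-en-5-yn-1-yl)copper | CC#CCC/C(C)=C\[Cu] | intermediate (not isolated)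
14 | (Z)-1-iodo-2-methylhept-1-en-5-yne | CC#CCC/C(C)=C\I | intermediate
15 | chloro[(2E,6Z)-7-iodo-6-methylhepta-2,6-dien-2-yl]zirconocene | C/C(=C\CC/C(C)=C\I)[Zr](Cl)(C1C=CC=C1)C1C=CC=C1 | intermediate (not isolated)
16 | [(2E,6Z)-7-iodo-6-methylhepta-2,6-dien-2-yl](methyl)zinc | C/C(=C\CC/C(C)=C\I)[Zn]C | intermediate (not isolated)
17 | methyl (E)-2-[(3S,6E,10Z)-5-hydroxy-11-iodo-6,10-dimethyl-2-oxo-3-(propan-2-yl)undeca-6,10-dien-1-yl]-4,4-dimethoxybut-2-enoate | COC(=O)/C(CC(=O)[C@@H](CC(O)/C(C)=C/CC/C(C)=C\I)C(C)C)=C/C(OC)OC | intermediate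
18 | methyl (E)-2-[(3S,6E,10Z)-11-iodo-6,10-dimethyl-2,5-dioxo-3-(propan-2-yl)undeca-6,10-dien-1-yl]-4,4-dimethoxybut-2-enoate | COC(=O)/C(CC(=O)[C@@H](CC(=O)/C(C)=C/CC/C(C)=C\I)C(C)C)=C/C(OC)OC | intermediate
19 | methyl (E)-2-[(3S,6E,10Z)-11-iodo-6,10-dimethyl-2,5-dioxo-3-(propan-2-yl)undeca-6,10-dien-1-yl]-4-oxobut-2-enoate | COC(=O)/C(CC(=O)[C@@H](CC(=O)/C(C)=C/CC/C(C)=C\I)C(C)C)=C/C=O | intermediate
20 | methyl (1E,4Z,8E,12S)-3-hydroxy-5,9-dimethyl-10,13-dioxo-12-(propan-2-yl)cyclotetradeca-1,4,8-triene-1-carboxylate | COC(=O)/C1=C/C(O)/C=C(C)\CC/C=C(C)/C(=O)C[C@@H](C(C)C)C(=O)C1 | intermediate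
21 | methyl (1E,4Z,8E,12S)-5,9-dimethyl-3,10,13-trioxo-12-(propan-2-yl)cyclotetradeca-1,4,8-triene-1-carboxylate (dienophile half) | COC(=O)/C1=C/C(=O)/C=C(C)\CC/C=C(C)/C(=O)C[C@@H](C(C)C)C(=O)C1 | intermediate
22 | geranyl bromide | CC(C)=CCC/C(C)=C/CBr | starting material
23 | trimethyl[(5E)-6,10-dimethylundeca-5,9-dien-1-yn-1-yl]silane | C[Si](C)(C)C#CCC/C=C(C)/CCC=C(C)C | intermediate (not isolated)
24 | (5E)-6,10-dimethylundeca-5,9-dien-1-yne | C#CCC/C=C(C)/CCC=C(C)C | intermediate
25 | dimethyl[(1E,5E)-2,6,10-trimethylundeca-1,5,9-trien-1-yl]alane | C[Al](C)/C=C(C)/CC/C=C(C)/CCC=C(C)C | intermediate (not isolated)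
26 | (1E,5E)-1-iodo-2,6,10-trimethylundeca-1,5,9-triene | I/C=C(C)/CC/C=C(C)/CCC=C(C)C | intermediate
27 | (2E,6E,10E)-11-iodo-2,6,10-trimethylundeca-2,6,10-trien-1-ol | OC/C(C)=C/CC/C(C)=C/CC/C(C)=C/I | intermediate
28 | (2E,6E,10E)-11-iodo-2,6,10-trimethylundeca-2,6,10-trien-1-yl acetate | CC(=O)OC/C(C)=C/CC/C(C)=C/CC/C(C)=C/I | intermediate
29 | (2E)-5-{(2S,3S)-3-[(3E)-4-iodo-3-methylbut-3-en-1-yl]-2-methyloxiran-2-yl}-2-methylpent-2-en-1-yl acetate | CC(=O)OC/C(C)=C/CC[C@]1(C)O[C@H]1CC/C(C)=C/I | intermediate
30 | (2E,6R,7S,10E)-7-hydroxy-11-iodo-6-[(4-methoxybenzyl)oxy]-2,6,10-trimethylundeca-2,10-dien-1-yl acetate | CC(=O)OC/C(C)=C/CC[C@@](C)(OCc1ccc(OC)cc1)[C@@H](O)CC/C(C)=C/I | intermediate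
31 | (2E,6R,7S,10E)-11-iodo-6-[(4-methoxybenzyl)oxy]-2,6,10-trimethylundeca-2,10-diene-1,7-diol | OC/C(C)=C/CC[C@@](C)(OCc1ccc(OC)cc1)[C@@H](O)CC/C(C)=C/I | intermediate
32 | {(2S,3S)-3-[(3R,4S,7E)-4-hydroxy-8-iodo-3-[(4-methoxybenzyl)oxy]-3,7-dimethyloct-7-en-1-yl]-2-methyloxiran-2-yl}methanol | OC[C@]1(C)O[C@H]1CC[C@@](C)(OCc1ccc(OC)cc1)[C@@H](O)CC/C(C)=C/I | intermediate (not isolated)
33 | (2S)-2-{(2R,5R,6S)-6-[(3E)-4-iodo-3-methylbut-3-en-1-yl]-5-[(4-methoxybenzyl)oxy]-5-methyloxan-2-yl}propane-1,2-diol | OC[C@](C)(O)[C@H]1CC[C@@](C)(OCc2ccc(OC)cc2)[C@H](CC/C(C)=C/I)O1 | intermediate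
34 | bis(triethylsilyl) ether of 33 | CC[Si](CC)(CC)OC[C@](C)(O[Si](CC)(CC)CC)[C@H]1CC[C@@](C)(OCc2ccc(OC)cc2)[C@H](CC/C(C)=C/I)O1 | intermediate
35 | (2R)-2-{(2R,5R,6S)-6-[(3E)-4-iodo-3-methylbut-3-en-1-yl]-5-[(4-methoxybenzyl)oxy]-5-methyloxan-2-yl}-2-[(triethylsilyl)oxy]propanal | O=C[C@](C)(O[Si](CC)(CC)CC)[C@H]1CC[C@@](C)(OCc2ccc(OC)cc2)[C@H](CC/C(C)=C/I)O1 | intermediate
36 | ethyl (4S,5S)-4-hydroxy-2-methylidene-5-(oxan-2-yl as in 35)-5-[(triethylsilyl)oxy]hexanoate | CCOC(=O)C(=C)C[C@H](O)[C@](C)(O[Si](CC)(CC)CC)[C@H]1CC[C@@](C)(OCc2ccc(OC)cc2)[C@H](CC/C(C)=C/I)O1 | intermediate (not isolated)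
37 | (5S)-5-[(1R)-1-hydroxy-1-{(2R,5R,6S)-6-[(3E)-4-iodo-3-methylbut-3-en-1-yl]-5-[(4-methoxybenzyl)oxy]-5-methyloxan-2-yl}ethyl]-3-methylideneoxolan-2-one | C=C1C[C@H](OC1=O)[C@](C)(O)[C@H]2CC[C@@](C)(OCc3ccc(OC)cc3)[C@H](CC/C(C)=C/I)O2 | intermediate
38 | (5S)-5-[(1R)-1-hydroxy-1-{(2R,5R,6S)-5-hydroxy-6-[(3E)-4-iodo-3-methylbut-3-en-1-yl]-5-methyloxan-2-yl}ethyl]-3-methylideneoxolan-2-one | C=C1C[C@H](OC1=O)[C@](C)(O)[C@H]2CC[C@@](C)(O)[C@H](CC/C(C)=C/I)O2 | intermediate
39 | tricyclic dienyl lactone (14-membered ring, tetrahydropyran bridge, fused (E)-α-alkylidene-γ-butyrolactone) | O=C1O[C@H]2C/C1=C\C=C(C)\CC[C@@H]3O[C@H](CC[C@@]3(C)O)[C@@]2(C)O | intermediate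
40 | hydroxy methyl ketone (acetyl on the diene ring, free secondary alcohol) | CC(=O)/C1=C/C=C(C)/CC[C@@H]2O[C@H](CC[C@@]2(C)O)[C@@](C)(O)[C@@H](O)C1 | intermediate
41 | triene triol (isopropenyl diene, free secondary alcohol) | C=C(C)/C1=C/C=C(C)/CC[C@@H]2O[C@H](CC[C@@]2(C)O)[C@@](C)(O)[C@@H](O)C1 | intermediate
42 | diene half (13-acetate of 41) | C=C(C)/C1=C/C=C(C)/CC[C@@H]2O[C@H](CC[C@@]2(C)O)[C@@](C)(O)[C@@H](OC(C)=O)C1 | intermediate
43 | bisglaucumlide C | COC(=O)[C@]12CC(=O)[C@H](C(C)C)CC(=O)/C(C)=C/CC/C(C)=C\C(=O)[C@H]1CC(C)=C1C[C@H](OC(C)=O)[C@](C)(O)[C@H]3CC[C@@](C)(O)[C@H](CC/C(C)=C/[C@@H]12)O3 | target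

**Step count and risks**

Total steps: 29. Longest linear sequence: 17 (steps 13–28, then step 29).

Steps most likely to fail:

Step 29. The cycloaddition may be slow, may go through the ketone-endo transition state or on the wrong face of either macrocycle, and the (Z)-dienone may isomerize on long heating. The fallback moves the cycloaddition ahead of the closure of the triketone ring. It sets out from enal 19 and diene 42: a thermal or Me2AlCl-promoted [4+2] of the open-chain (E)-4-oxobut-2-enoate with 42 should give the cyclohexenecarbaldehyde F1, with the chain-bearing carbon substituent exo. Nozaki–Hiyama–Kishi macrocyclization (CrCl2, NiCl2 cat., DMSO, high dilution) of the alkenyl iodide onto the ring aldehyde then closes the 14-membered ring as the carbinol F2. Dess–Martin oxidation of F2 comes back to the route at 43.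

Step 25. β-Hydride elimination may go into the lactone ring (butenolide), the substrate may oligomerize, or the new olefin may form with mixed geometry. The fallback closes the ring by olefin metathesis. It sets out from 38: Stille coupling with tributyl(vinyl)stannane (Pd(PPh3)4, CuI, DMF) gives the terminal diene lactone F3. Second-generation Hoveyda–Grubbs catalyst (toluene, 80 °C, 2 mM) then joins the exocyclic methylene and the terminal vinyl group with loss of ethene and comes back to the route at 39.

Step 23. Facial selectivity at the hindered α-silyloxy aldehyde may be poor, or the electron-poor allylsilane may not add. The fallback replaces substrate control by catalyst control. It sets out from 35: chromium-catalysed asymmetric 2-(alkoxycarbonyl)allylation with ethyl 2-(bromomethyl)acrylate (CrCl2 cat., Mn, Me3SiCl, chiral oxazoline–sulfonamide ligand, THF; no nickel, so the alkenyl iodide stays untouched) gives hydroxy ester 36 after desilylation of the new carbinol. This is lactonized and desilylated with TsOH as before and comes back to the route at 37; no compound outside the list arises (entry F0).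

Further compounds
F1 | step 29 | cyclohexenecarbaldehyde from 19 and 42 (open-chain adduct with alkenyl iodide side chain) | COC(=O)[C@]1(CC(=O)[C@H](C(C)C)CC(=O)/C(C)=C/CC/C(C)=C\I)[C@@H](C=O)CC(C)=C2C[C@H](OC(C)=O)[C@](C)(O)[C@H]3CC[C@@](C)(O)[C@H](CC/C(C)=C/[C@H]12)O3
F2 | step 29 | macrocyclic bis-allylic alcohol (43 with CH(OH) in place of the dienone carbonyl) | COC(=O)[C@]12CC(=O)[C@H](C(C)C)CC(=O)/C(C)=C/CC/C(C)=C\C(O)[C@H]1CC(C)=C1C[C@H](OC(C)=O)[C@](C)(O)[C@H]3CC[C@@](C)(O)[C@H](CC/C(C)=C/[C@@H]12)O3
F3 | step 25 | terminal diene lactone (38 with vinyl in place of iodine) | C=C1C[C@H](OC1=O)[C@](C)(O)[C@H]2CC[C@@](C)(O)[C@H](CC/C(C)=C/C=C)O2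
F0 | step 23 | none | none
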